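**Retrosynthetic overview**
- Target ⇐ global O‑demethylation of its tri‑O‑methyl ether ⇐ Raney Ni desulfurization of a macrocyclic bis(1,3‑dithiane).
- Key disconnection: both benzylic C–C bonds of the C14 bridge at once. A dilithiated bis(2‑aryl‑1,3‑dithiane), i.e. two aroyl anion equivalents on one diaryl ether, is joined to 1,12‑dibromododecane; the second alkylation closes the 21‑membered ring.
- Bis‑dithiane ⇐ diaryl ether dialdehyde ⇐ Ullmann C–O coupling of 3‑bromo‑2,5‑dimethoxybenzaldehyde (by O‑methylation of the bromosalicylaldehyde) with 3‑hydroxy‑5‑methoxybenzaldehyde.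
- Ring order: both benzene rings are bought, the diaryl ether is made first, and the macrocycle (the only ring formed) is closed in the key step.

Assumption: the target has no stereocentre and its 21‑membered ring is too large for stable planar chirality, so it is one achiral compound and no stereocontrol is needed. Ring A is the 1,3,5‑trisubstituted ring; ring B is the hydroquinone ring.

**Step 1**
Reactants: 1 3‑bromo‑2‑hydroxy‑5‑methoxybenzaldehyde
Product: 2 3‑bromo‑2,5‑dimethoxybenzaldehyde
Conditions: MeI (1.5 equiv), K2CO3 (2 equiv), DMF, rt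
Reagents that add atoms: iodomethane, CI
Why: Williamson ether synthesis on the acidic salicylaldehyde phenol, which removes the free ortho‑OH that would otherwise interfere with the copper coupling of the neighbouring bromide.

**Step 2**
Reactants: 2 3‑bromo‑2,5‑dimethoxybenzaldehyde; 3 3‑hydroxy‑5‑methoxybenzaldehyde
Product: 4 3‑(3‑formyl‑5‑methoxyphenoxy)‑2,5‑dimethoxybenzaldehyde
Conditions: CuI (10 mol %), picolinic acid (20 mol %), K3PO4 (2 equiv), DMSO, 90 °C
Reagents that add atoms: none
Why: Ullmann‑type diaryl ether synthesis, in which monovalent copper with picolinic acid couples ortho‑substituted aryl bromides with phenols under mild base and the two non‑enolisable aryl aldehydes survive K3PO4 in dry DMSO.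

**Step 3**
Reactants: 4 3‑(3‑formyl‑5‑methoxyphenoxy)‑2,5‑dimethoxybenzaldehyde
Product: 5 2‑[3‑[3‑(1,3‑dithian‑2‑yl)‑5‑methoxyphenoxy]‑2,5‑dimethoxyphenyl]‑1,3‑dithiane
Conditions: propane‑1,3‑dithiol (2.4 equiv), BF3·OEt2 (0.3 equiv), CH2Cl2, 0 °C → rt
Reagents that add atoms: propane‑1,3‑dithiol, SCCCS
Why: Lewis‑acid‑catalysed dithioacetalization turns both electrophilic formyl carbons into acidic 2‑aryl‑1,3‑dithiane C–H positions, with water as the only by‑product and the aryl ethers untouched.

**Step 4**
Reactants: 5 2‑[3‑[3‑(1,3‑dithian‑2‑yl)‑5‑methoxyphenoxy]‑2,5‑dimethoxyphenyl]‑1,3‑dithiane; 6 1,12‑dibromododecane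
Product: 9 macrocyclic bis(1,3‑dithiane) (21‑membered ring; the two benzylic carbons of the 14‑carbon bridge are each C2 of a spiro 1,3‑dithiane; three OMe groups), via dilithiated bis‑dithiane 7 (not isolated), via lithiated bromododecyl bis‑dithiane 8 (not isolated)
Conditions: n‑BuLi (2.1 equiv), THF, −78 → −20 °C; then simultaneous syringe‑pump addition of the dianion and 6 (1.0 equiv) into THF, −20 °C → rt, final 2 mM
Reagents that add atoms: none
Why: Corey–Seebach umpolung, in which n‑BuLi removes each 2‑aryl‑dithiane C–H far faster than it ortho‑lithiates the methoxyarenes at low temperature, the two masked aroyl anions displace the primary bromides by SN2, and under pseudo‑high dilution the second alkylation is the closure of the strain‑free 21‑membered ring, so both benzylic C–C bonds form in one operation and no stereocentre is created.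

**Step 5**
Reactants: 9 macrocyclic bis(1,3‑dithiane)
Product: 10 tri‑O‑methyl ether of the target (21‑membered macrocycle with a (CH2)14 bridge; ring A 5‑OMe, ring B 2,5‑di‑OMe)
Conditions: Raney Ni (W‑2, large excess), EtOH/THF, reflux
Reagents that add atoms: none
Why: Mozingo‑type Raney Ni desulfurization hydrogenolyses all four benzylic C–S bonds to leave two CH2 groups, while aryl methyl ethers and the diaryl ether are inert at this temperature.

**Step 6**
Reactants: 10 tri‑O‑methyl ether of the target
Product: 11 target CNP0393720.0 (ring A: 3‑aryloxy‑5‑alkylphenol; ring B: 2‑alkyl‑6‑aryloxyhydroquinone; (CH2)14 bridge)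
Conditions: BBr3 (6 equiv), CH2Cl2, −78 °C → rt; then H2O, 0 °C, under Ar
Reagents that add atoms: none
Why: Lewis‑acid ether cleavage, in which BBr3 binds each methoxy oxygen and bromide removes the methyl group by SN2, the diaryl ether being safe because bromide cannot attack an sp2 carbon, and hydrolysis of the aryl borates frees the three phenols (argon work‑up protects the hydroquinone ring from air oxidation).

**Compound list**
1 | 3‑bromo‑2‑hydroxy‑5‑methoxybenzaldehyde | O=Cc1cc(OC)cc(Br)c1O | starting material
2 | 3‑bromo‑2,5‑dimethoxybenzaldehyde | O=Cc1cc(OC)cc(Br)c1OC | intermediate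
3 | 3‑hydroxy‑5‑methoxybenzaldehyde | O=Cc1cc(O)cc(OC)c1 | starting material
4 | 3‑(3‑formyl‑5‑methoxyphenoxy)‑2,5‑dimethoxybenzaldehyde | COc1cc(C=O)cc(Oc2cc(OC)cc(C=O)c2OC)c1 | intermediate
5 | 2‑[3‑[3‑(1,3‑dithian‑2‑yl)‑5‑methoxyphenoxy]‑2,5‑dimethoxyphenyl]‑1,3‑dithiane | COc1cc(Oc2cc(OC)cc(C3SCCCS3)c2OC)cc(C3SCCCS3)c1 | intermediate
6 | 1,12‑dibromododecane | BrCCCCCCCCCCCCBr | starting material
7 | dilithiated bis‑dithiane (5 with lithium on C2 of each dithiane) | COc1cc(Oc2cc(OC)cc(C3([Li])SCCCS3)c2OC)cc(C3([Li])SCCCS3)c1 | intermediate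
8 | lithiated bromododecyl bis‑dithiane (ring A dithiane C2 carries a 12‑bromododecyl chain, ring B dithiane C2 carries lithium; the opposite order of alkylation leads to the same product) | COc1cc(Oc2cc(OC)cc(C3([Li])SCCCS3)c2OC)cc(C3(CCCCCCCCCCCCBr)SCCCS3)c1 | intermediate
9 | macrocyclic bis(1,3‑dithiane): 21‑membered diaryl ether macrocycle, both benzylic bridge carbons spiro‑fused as C2 of 1,3‑dithianes, twelve CH2 between them, three OMe | COc1cc2cc(c1)Oc1cc(OC)cc(c1OC)C1(SCCCS1)CCCCCCCCCCCCC21SCCCS1 | intermediate
10 | tri‑O‑methyl ether of the target: 21‑membered diaryl ether macrocycle with a (CH2)14 bridge, ring A 5‑OMe, ring B 2,5‑di‑OMe | COc1cc2cc(c1)Oc1cc(OC)cc(c1OC)CCCCCCCCCCCCCC2 | intermediate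
11 | CNP0393720.0, macrocyclic diaryl ether triol | Oc1cc2cc(c1)Oc1cc(O)cc(c1O)CCCCCCCCCCCCCC2 | target

**Totals**
Total steps: 6. Longest linear sequence: 6 (1 → 2 → 4 → 5 → 9 → 10 → 11).

**Three steps most likely to fail**

Risk 1, step 4 (double alkylative macrocyclization; oligomers compete with ring closure). The fallback sets out from 5 and comes back at 10. Compound 5 is dilithiated as before (n‑BuLi, THF, −78 → −20 °C) and quenched at normal concentration with 7‑bromohept‑1‑ene (2.5 equiv). These two ordinary intermolecular Corey–Seebach alkylations give the bis(hept‑6‑enyl) bis‑dithiane F1. Ring‑closing metathesis with the second‑generation Grubbs catalyst (H2IMes)(PCy3)Cl2Ru=CHPh (5–10 mol %, CH2Cl2, 2 mM, 40 °C) then closes the same 21‑membered ring as the macrocyclic alkene bis‑dithiane F2 (E/Z mixture, E drawn; the geometry is irrelevant). Raney Ni (W‑2) in EtOH/THF at reflux under H2 removes both dithianes and saturates the alkene, giving 10.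

Risk 2, step 2 (Ullmann coupling of a hindered ortho‑methoxy bromide in the presence of two aldehydes). The fallback sets out from 2 and comes back at 4. It reverses the role of ring B from aryl electrophile to aryl nucleophile. Miyaura borylation of 2 (B2pin2, Pd(dppf)Cl2 3 mol %, KOAc, dioxane, 90 °C) gives 2,5‑dimethoxy‑3‑(4,4,5,5‑tetramethyl‑1,3,2‑dioxaborolan‑2‑yl)benzaldehyde F3. Chan–Lam–Evans oxidative coupling of F3 with phenol 3 (Cu(OAc)2 20 mol %, pyridine, 4 Å molecular sieves, O2, MeCN, 40 °C) forms the diaryl ether under near‑neutral conditions and gives 4.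

Risk 3, step 5 (Raney Ni on two hindered quaternary dithianes; incomplete desulfurization or over‑reduction). The fallback sets out from 9 and comes back at 10. It separates unmasking from reduction. Non‑oxidative alkylative hydrolysis (MeI, CaCO3, MeCN/H2O 9:1, 60 °C) is chosen so that the hydroquinone dimethyl ether ring is not oxidised, and gives the macrocyclic diaryl diketone F4. Wolff–Kishner reduction (Huang‑Minlon: N2H4·H2O, KOH, diethylene glycol, 130 → 200 °C) converts both carbonyls to CH2 and gives 10. Any partial O‑demethylation at this stage is harmless because step 6 removes all methyl groups.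

**Further compounds**
F1 | step 4 | bis(hept‑6‑enyl) bis‑dithiane (5 with a hept‑6‑enyl group on C2 of each dithiane) | COc1cc(Oc2cc(OC)cc(C3(CCCCCC=C)SCCCS3)c2OC)cc(C3(CCCCCC=C)SCCCS3)c1
F2 | step 4 | macrocyclic alkene bis‑dithiane (9 with an E C=C between bridge carbons 7 and 8) | COc1cc2cc(c1)Oc1cc(OC)cc(c1OC)C1(SCCCS1)CCCCC/C=C/CCCCCC21SCCCS1
F3 | step 2 | 2,5‑dimethoxy‑3‑(4,4,5,5‑tetramethyl‑1,3,2‑dioxaborolan‑2‑yl)benzaldehyde | O=Cc1cc(OC)cc(B2OC(C)(C)C(C)(C)O2)c1OC
F4 | step 5 | macrocyclic diketone (10 with both benzylic bridge carbons as C=O) | COc1cc2cc(c1)Oc1cc(OC)cc(c1OC)C(=O)CCCCCCCCCCCCC2=O
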